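| flask | starting material | temperature | remark | time |
|---|---|---|---|---|
| winter | 0.14 M | 20 °C | run made earlier |  |
| spring | 0.22 M | 38 °C | run made earlier |  |
| north-west | 0.10 M | 50 °C |  | 50 min |
| south | 0.10 M | 25 °C |  | 50 min |

| run | time / min | side product A / % | over-reaction product / % | starting material / % | target / % | side product B / % |
|---|---|---|---|---|---|---|
| winter | 12.0 | 12.1 | 3.1 | 78.0 | 7.2 | 0 |
| winter | 25.0 | 21.8 | 8.5 | 59.5 | 8.3 | 0.2 |
| winter | 40.0 | 30.2 | 15.7 | 43.4 | 8.0 | 0.5 |
| winter | 50.0 | 35.1 | 20.1 | 35.1 | 7.5 | 0 |
| spring | 6.00 | 35.8 | 20.7 | 32.9 | 7.7 | 0.4 |
| spring | 12.0 | 47.6 | 34.5 | 10.4 | 2.6 | 1.0 |
| spring | 20.0 | 52.4 | 40.5 | 2.2 | 1.1 | 0.6 |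
| spring | 25.0 | 52.2 | 41.5 | 0.8 | 0 | 0.8 |

(each reading ± 0.3 percentage points)

- percent here means starting material units held: one side product C counts as two
- reactions considered so far: starting material -> target; starting material <-> intermediate A; starting material -> side product A; intermediate A <-> intermediate B; intermediate A -> intermediate C; intermediate C -> side product B; target -> over-reaction product; starting material + intermediate C -> side product C; starting material -> decomposition product

1. which of these there is most of at the end, counted by the starting material in it, north-west (over-reaction product / side product B / starting material / side product A / target)
2. which of these there is most of at the end, counted by the starting material in it, south (over-reaction product / side product B / starting material / side product A / target)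
3. how much there is at the end of the one of these that leads, in percent of the starting material charged: north-west
4. how much there is at the end of the one of these that leads, in percent of the starting material charged: south

1. The constants come first, and with them the order. For first-order loss, the rate constant k = ln(charged/left)/t. The winter run gives 0.0207 /min at 12.0 min and 0.0209 /min at 50.0 min. The winter run's starting material therefore reads as first order in its own concentration, and this reckoning takes its percentages across charges. The spring run reads 0.189 /min.

2. First rung in the winter run: target. Target and over-reaction product together hold q = 42.5% of the starting material consumed by the last reading. At target's highest reading, at 25.0 min, making is taken to balance loss, so its loss constant reads 0.0638 /min and its half-life 10.9 min. That is shorter than the starting material's 33.1 min, so target follows the starting material down and passes on to over-reaction product.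

3. Next rung: the starting material. Interpolating ln k linearly in temperature gives south 0.0386 /min, hence 14.5% left at 50 min. Extrapolating to north-west gives a half-life of 0.849 min, far shorter than the 50 min allowed, so conversion there counts as complete.

4. Last rung: side product A, which reads 52.4% and then 52.2% in the spring run, with no visible loss. Its amount is therefore taken as s times the fraction consumed, where s is the branching share (selectivity), side product A per starting material consumed, as read: 54.1% in the winter run, 52.6% in the spring run, mean 53.4%.

5. My reckoning: side product A leads in south with 45.6% and in north-west with 53.4%.

6. The forecast names side product A for north-west and side product A for south, at 52% and 46%: “Side product A takes a steady 53–54% of the starting material consumed at both temperatures and does not decay.”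

7. Side product A leads in both flasks, with 52.5% in north-west and 46.1% in south.

    starting material → target (k = 0.0167 /min, Ea = 92.0 kJ/mol)
    starting material ⇌ intermediate A (K = 37.0, k = 0.00157 /min, Ea = 105 kJ/mol, ΔH = 1.00 kJ/mol)
    starting material → side product A (k = 0.0211 /min, Ea = 92.0 kJ/mol)
    intermediate A ⇌ intermediate B (K = 2.49, k = 0.0259 /min, Ea = 79.0 kJ/mol, ΔH = −31.0 kJ/mol)
    intermediate A → intermediate C (k = 0.00709 /min, Ea = 85.0 kJ/mol)
    intermediate C → side product B (k = 0.0183 /min, Ea = 100 kJ/mol)
    target → over-reaction product (k = 0.102 /min, Ea = 88.0 kJ/mol)
    starting material + intermediate C → side product C (k = 0.341 /M/min, Ea = 47.0 kJ/mol)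
    starting material → decomposition product (k = 1.57 × 10⁻⁵ /min, Ea = 102 kJ/mol)
    (constants at 25 °C)

In south, starting material goes to side product A 1.3 times as fast as to target at the start. Target's half-life by its step to over-reaction product alone is 6.8 min, and south ends with 3.55% of target beside 32.9% of over-reaction product. With south's 13.9% left, s gives 46.0%.

In the flask like south kept at 0 °C, 93.7% of starting material remains, so s gives 3.36% of side product A. The computed amount is 3.42%.

The readings are simulated with constants of no real substance, and the scatter is random.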